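**Retrosynthetic overview**

1. The target is a 4-hydroxy-6-methoxyphthalide (benzene ring fused to a γ-lactone ring) whose 5-oxygen carries an (2E,6E)-11-acetoxy-3,7,11-trimethyldodeca-2,6-dienyl chain; chain atoms are counted C1′ (OCH2) to C11′ (C(CH3)2OAc).
2. Key disconnection: the C5′(sp3)–C6′(sp2) bond, made in the last step by a one-pot 9-BBN hydroboration / B-alkyl Suzuki–Miyaura union of an unprotected dienyl aryl ether phthalide with an (E)-alkenyl iodide that already carries the tertiary acetate.
3. Enabling feature: C4′–C5′ is a saturated two-carbon link next to the C2′=C3′ alkene, so one hydrogenation level lower it is the vinyl end of a C2′=C3′–C4′=C5′ diene that takes boron only at C5′. C6′ is the unsubstituted CH end of the C6′=C7′(CH3) alkene, available with E geometry from a terminal alkyne by syn-methylalumination and iodination.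
4. Further disconnections: O–C1′ (4-O-selective alkylation of methyl 3,4-dihydroxy-5-methoxybenzoate with a dienyl bromide), the aryl–CH2 bond of the lactone (phenoxide-directed ortho-formylation) and the lactone C–O bond.
5. Ring order: the benzene ring is purchased; the γ-lactone ring is the only ring made (step 8); the key step closes no ring.

Key step: step 9

Assumption: the phenolic OH next to the lactone CH2 is carried unprotected throughout, and methyl hex-5-ynoate, (2E)-3-methylpent-2-en-4-yn-1-ol and methyl 3,4-dihydroxy-5-methoxybenzoate are taken as purchasable.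

**Route**

Step 1
Reactants: 1 methyl hex-5-ynoate
Product: 2 2-methylhept-6-yn-2-ol
Conditions: MeMgBr (3.3 equiv), THF, 0 °C to rt; aq. NH4Cl
Reagents that add atoms: methylmagnesium bromide, C[Mg]Br
Why: Double Grignard addition to the ester should give the tertiary carbinol, the acetylenic C–H only consuming one further equivalent of MeMgBr as the magnesium acetylide that is reprotonated on work-up.

Step 2
Reactants: 2 2-methylhept-6-yn-2-ol
Product: 4 (6E)-7-iodo-2,6-dimethylhept-6-en-2-ol, via alkenylalane 3 (not isolated)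
Conditions: Me3Al (3.5 equiv), Cp2ZrCl2 (0.3 equiv), CH2Cl2, 0 °C to rt; then I2, THF, −30 to 0 °C; aq. K2CO3 work-up
Reagents that add atoms: trimethylaluminium, C[Al](C)C; iodine, II
Why: In the Negishi zirconium-catalysed carboalumination the hydroxyl is first capped as its dimethylaluminium alkoxide, methyl and aluminium then add syn across the terminal alkyne with methyl on the internal carbon, and iodinolysis of the C–Al bond with retention should fix the E geometry of the alkenyl iodide.

Step 3
Reactants: 4 (6E)-7-iodo-2,6-dimethylhept-6-en-2-ol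
Product: 5 (6E)-7-iodo-2,6-dimethylhept-6-en-2-yl acetate
Conditions: Ac2O, Et3N, DMAP (0.3 equiv), CH2Cl2, 35 °C
Reagents that add atoms: acetic anhydride, CC(=O)OC(C)=O
Why: Steglich-type DMAP-catalysed acylation through the N-acetylpyridinium ion should acetylate the hindered tertiary alcohol without ionisation or elimination, the alkenyl iodide being inert.

Step 4
Reactants: 6 (2E)-3-methylpent-2-en-4-yn-1-ol
Product: 7 (2E)-3-methylpenta-2,4-dien-1-ol
Conditions: Zn dust activated with Cu(OAc)2 and AgNO3, MeOH/H2O, 40 °C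
Reagents that add atoms: none
Why: The Boland reduction with activated zinc should reduce only the conjugated terminal alkyne to the vinyl group, without over-reduction and without touching the E trisubstituted alkene.

Step 5
Reactants: 7 (2E)-3-methylpenta-2,4-dien-1-ol
Product: 8 (3E)-5-bromo-3-methylpenta-1,3-diene
Conditions: PBr3 (0.4 equiv), Et2O, −20 °C, dark; used crude at once
Reagents that add atoms: phosphorus tribromide, BrP(Br)Br
Why: SN2 bromination of the primary allylic alcohol through its phosphite ester at low temperature should keep the conjugated diene and its E geometry.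

Step 6
Reactants: 8 (3E)-5-bromo-3-methylpenta-1,3-diene; 9 methyl 3,4-dihydroxy-5-methoxybenzoate
Product: 10 methyl 3-hydroxy-5-methoxy-4-{[(2E)-3-methylpenta-2,4-dien-1-yl]oxy}benzoate
Conditions: KHCO3 (1.2 equiv), DMF, 0 °C to rt
Reagents that add atoms: none
Why: In this Williamson etherification only the 4-OH, para to the ester, is acidic enough to be deprotonated by hydrogencarbonate, so its phenoxide should attack the primary dienyl carbon in an SN2 sense while the 3-OH stays free.

Step 7
Reactants: 10 methyl 3-hydroxy-5-methoxy-4-{[(2E)-3-methylpenta-2,4-dien-1-yl]oxy}benzoate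
Product: 11 methyl 2-formyl-3-hydroxy-5-methoxy-4-{[(2E)-3-methylpenta-2,4-dien-1-yl]oxy}benzoate
Conditions: MgCl2 (3 equiv), Et3N (6 equiv), (CH2O)n (8 equiv), MeCN, 80 °C; 1 M HCl work-up
Reagents that add atoms: paraformaldehyde (formaldehyde), C=O
Why: In the magnesium-mediated ortho-formylation of phenols (Casnati–Skattebøl) the magnesium phenoxide delivers formaldehyde only to an ortho position, C2 is the single free position ortho to the 3-OH and is also para to the 5-OMe, and the hydroxymethyl intermediate is oxidised by a second formaldehyde through Oppenauer-type hydride transfer.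

Step 8
Reactants: 11 methyl 2-formyl-3-hydroxy-5-methoxy-4-{[(2E)-3-methylpenta-2,4-dien-1-yl]oxy}benzoate
Product: 13 4-hydroxy-6-methoxy-5-{[(2E)-3-methylpenta-2,4-dien-1-yl]oxy}isobenzofuran-1(3H)-one, via hydroxymethyl benzoate 12 (not isolated)
Conditions: NaBH4, MeOH/THF, 0 °C; then 1 M HCl, rt
Reagents that add atoms: none
Why: Chemoselective borohydride reduction of the aldehyde should give a benzylic alcohol held next to the methyl ester, which closes the γ-lactone by intramolecular acyl substitution (5-exo-trig) with loss of methanol, while ester, diene and aryl ether are inert to NaBH4.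

Step 9
Reactants: 13 4-hydroxy-6-methoxy-5-{[(2E)-3-methylpenta-2,4-dien-1-yl]oxy}isobenzofuran-1(3H)-one; 5 (6E)-7-iodo-2,6-dimethylhept-6-en-2-yl acetate
Product: 15 farnesylemefuranone F, via B-alkyl-9-BBN adduct 14 (not isolated)
Conditions: 9-BBN dimer (1.2 equiv), THF, 0 °C to rt; then Pd(dppf)Cl2 (5 mol %), AsPh3 (5 mol %), 3 M aq. K3PO4, DMF, rt; 1 M HCl work-up
Reagents that add atoms: none
Why: After the free 4-OH has consumed one equivalent of 9-BBN as its borinate (H2 evolution), 9-BBN adds syn across the monosubstituted C4′=C5′ bond of the conjugated diene with boron on the terminal carbon C5′; zerovalent palladium formed from Pd(dppf)Cl2 then inserts into the C–I bond of 5, the base-activated alkylborate transfers C5′ to palladium, and reductive elimination forges the C5′–C6′ sp3–sp2 bond. The closest known reaction type is the B-alkyl Suzuki–Miyaura coupling of 9-BBN adducts of terminal dienes with (E)-1-iodo-2-methylalk-1-enes used for isoprenoid chain extension. No ring is closed and no stereocentre is created; the stereochemical content is the two alkene geometries, C2′=C3′ being untouched and C6′=C7′ carried over from 5 because oxidative addition and reductive elimination are stereoretentive. The step needs anti-Markovnikov regioselectivity, secured by the steric demand of 9-BBN; chemoselectivity for the vinyl group over the trisubstituted alkene and the lactone carbonyl, secured by the low reactivity of 9-BBN towards both at room temperature; and oxidative addition into the alkenyl iodide rather than ionisation of the trisubstituted allylic aryl ether, secured by the much faster reaction of alkenyl iodides with the dppf-ligated catalyst at room temperature. Acidic work-up should reclose any lactone opened by the aqueous base and release the phenol, and the tertiary acetate is too hindered to be saponified under these conditions.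

**Compound list**

1 | methyl hex-5-ynoate | COC(=O)CCCC#C | starting material
2 | 2-methylhept-6-yn-2-ol | CC(C)(O)CCCC#C | intermediate
3 | dimethyl{(1E)-6-[(dimethylalumanyl)oxy]-2,6-dimethylhept-1-en-1-yl}alumane (alkenylalane) | C[Al](C)OC(C)(C)CCC/C(C)=C/[Al](C)C | intermediate
4 | (6E)-7-iodo-2,6-dimethylhept-6-en-2-ol | CC(C)(O)CCC/C(C)=C/I | intermediate
5 | (6E)-7-iodo-2,6-dimethylhept-6-en-2-yl acetate | CC(=O)OC(C)(C)CCC/C(C)=C/I | intermediate
6 | (2E)-3-methylpent-2-en-4-yn-1-ol | OC/C=C(\C)C#C | starting material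
7 | (2E)-3-methylpenta-2,4-dien-1-ol | OC/C=C(\C)C=C | intermediate
8 | (3E)-5-bromo-3-methylpenta-1,3-diene | BrC/C=C(\C)C=C | intermediate
9 | methyl 3,4-dihydroxy-5-methoxybenzoate | COC(=O)c1cc(O)c(O)c(OC)c1 | starting material
10 | methyl 3-hydroxy-5-methoxy-4-{[(2E)-3-methylpenta-2,4-dien-1-yl]oxy}benzoate | COC(=O)c1cc(OC)c(OC/C=C(\C)C=C)c(O)c1 | intermediate
11 | methyl 2-formyl-3-hydroxy-5-methoxy-4-{[(2E)-3-methylpenta-2,4-dien-1-yl]oxy}benzoate | COC(=O)c1cc(OC)c(OC/C=C(\C)C=C)c(O)c1C=O | intermediate
12 | methyl 3-hydroxy-2-(hydroxymethyl)-5-methoxy-4-{[(2E)-3-methylpenta-2,4-dien-1-yl]oxy}benzoate | COC(=O)c1cc(OC)c(OC/C=C(\C)C=C)c(O)c1CO | intermediate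
13 | 4-hydroxy-6-methoxy-5-{[(2E)-3-methylpenta-2,4-dien-1-yl]oxy}isobenzofuran-1(3H)-one | COc1cc2c(c(O)c1OC/C=C(\C)C=C)COC2=O | intermediate
14 | 4-[(9-borabicyclo[3.3.1]nonan-9-yl)oxy]-5-{[(2E)-5-(9-borabicyclo[3.3.1]nonan-9-yl)-3-methylpent-2-en-1-yl]oxy}-6-methoxyisobenzofuran-1(3H)-one | COc1cc2c(c(OB3C4CCCC3CCC4)c1OC/C=C(\C)CCB1C3CCCC1CCC3)COC2=O | intermediate
15 | farnesylemefuranone F, (6E,10E)-12-[(4-hydroxy-6-methoxy-1-oxo-1,3-dihydroisobenzofuran-5-yl)oxy]-2,6,10-trimethyldodeca-6,10-dien-2-yl acetate | COc1cc2c(c(O)c1OC/C=C(\C)CC/C=C(\C)CCCC(C)(C)OC(C)=O)COC2=O | target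

**Step count and risks**

Total step count: 9. Longest linear sequence: 6 steps (steps 4, 5, 6, 7, 8, 9, from compound 6 to compound 15).

Steps most likely to fail:

1. Step 9 (key step). What may go wrong: ionisation of the allylic aryl ether by zerovalent palladium with loss of the phenoxide, or diversion of the borane by the free phenol and slow reduction of the lactone, so that alkyl transfer is starved. The fallback moves the C–C coupling to a substrate without the arene and attaches the arene afterwards; it sets out from 7 and 5 and comes back at 15.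
   - 9-BBN (2.3 equiv) should convert dienol 7 into the O,C-bis-boryl species 9-{[(2E)-5-(9-borabicyclo[3.3.1]nonan-9-yl)-3-methylpent-2-en-1-yl]oxy}-9-borabicyclo[3.3.1]nonane F1.
   - Coupling with 5 (Pd(dppf)Cl2, aq. K3PO4, DMF, rt) should give (6E,10E)-12-hydroxy-2,6,10-trimethyldodeca-6,10-dien-2-yl acetate F2; an allylic alcohol is not ionised by zerovalent palladium.
   - Appel bromination (CBr4, PPh3, CH2Cl2, 0 °C) should give (6E,10E)-12-bromo-2,6,10-trimethyldodeca-6,10-dien-2-yl acetate F3.
   - 4-O-selective alkylation of 9 (KHCO3, DMF) should give methyl 4-{[(2E,6E)-11-acetoxy-3,7,11-trimethyldodeca-2,6-dien-1-yl]oxy}-3-hydroxy-5-methoxybenzoate F4.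
   - Magnesium-mediated ortho-formylation (MgCl2, Et3N, (CH2O)n) should give methyl 4-{[(2E,6E)-11-acetoxy-3,7,11-trimethyldodeca-2,6-dien-1-yl]oxy}-2-formyl-3-hydroxy-5-methoxybenzoate F5.
   - NaBH4 reduction should give methyl 4-{[(2E,6E)-11-acetoxy-3,7,11-trimethyldodeca-2,6-dien-1-yl]oxy}-3-hydroxy-2-(hydroxymethyl)-5-methoxybenzoate F6, which lactonises on acidic work-up to 15.

2. Step 7. What may go wrong: sluggish electrophilic attack at the crowded position between ester and phenoxide, or degradation of the diene by hot formaldehyde and the magnesium Lewis acid. The fallback builds the lactone by directed ortho-metalation before the diene is present; it sets out from 9 and comes back at 13.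
   - MOMCl/i-Pr2NEt should give methyl 3-methoxy-4,5-bis(methoxymethoxy)benzoate F7.
   - Aminolysis with Et2NH/i-PrMgCl (THF) should give N,N-diethyl-3-methoxy-4,5-bis(methoxymethoxy)benzamide F8.
   - s-BuLi/TMEDA (THF, −78 °C) should lithiate between the amide and the neighbouring OMOM group, the two strongest directing groups, to give N,N-diethyl-2-lithio-5-methoxy-3,4-bis(methoxymethoxy)benzamide F9.
   - DMF quench should give N,N-diethyl-2-formyl-5-methoxy-3,4-bis(methoxymethoxy)benzamide F10.
   - NaBH4 should give N,N-diethyl-2-(hydroxymethyl)-5-methoxy-3,4-bis(methoxymethoxy)benzamide F11.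
   - HCl in MeOH at 60 °C should lactonise and remove both MOM groups to give 4,5-dihydroxy-6-methoxyisobenzofuran-1(3H)-one F12.
   - Alkylation with 8 (KHCO3, DMF) at the 5-OH, which is para to the lactone carbonyl and the more acidic, should give 13.

3. Step 6. What may go wrong: alkylation at the wrong phenol or at both, and SN2′ attack or E/Z scrambling of the labile dienyl bromide. The fallback leaves only one phenol free and avoids the bromide; it sets out from 9 and comes back at 10.
   - Ac2O/pyridine should give methyl 3,4-diacetoxy-5-methoxybenzoate F13.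
   - One equivalent of pyrrolidine (MeCN, 0 °C) should cleave the more activated acetate para to the ester to give methyl 3-acetoxy-4-hydroxy-5-methoxybenzoate F14.
   - Mitsunobu etherification with dienol 7 (PPh3, DIAD, THF, 0 °C) should give methyl 3-acetoxy-5-methoxy-4-{[(2E)-3-methylpenta-2,4-dien-1-yl]oxy}benzoate F15.
   - Methanolysis (K2CO3, MeOH, 0 °C) should give 10.

**Further compounds**

F1 | step 9 | 9-{[(2E)-5-(9-borabicyclo[3.3.1]nonan-9-yl)-3-methylpent-2-en-1-yl]oxy}-9-borabicyclo[3.3.1]nonane | O(B1C2CCCC1CCC2)C/C=C(\C)CCB1C2CCCC1CCC2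
F2 | step 9 | (6E,10E)-12-hydroxy-2,6,10-trimethyldodeca-6,10-dien-2-yl acetate | OC/C=C(\C)CC/C=C(\C)CCCC(C)(C)OC(C)=O
F3 | step 9 | (6E,10E)-12-bromo-2,6,10-trimethyldodeca-6,10-dien-2-yl acetate | BrC/C=C(\C)CC/C=C(\C)CCCC(C)(C)OC(C)=O
F4 | step 9 | methyl 4-{[(2E,6E)-11-acetoxy-3,7,11-trimethyldodeca-2,6-dien-1-yl]oxy}-3-hydroxy-5-methoxybenzoate | COC(=O)c1cc(OC)c(OC/C=C(\C)CC/C=C(\C)CCCC(C)(C)OC(C)=O)c(O)c1
F5 | step 9 | methyl 4-{[(2E,6E)-11-acetoxy-3,7,11-trimethyldodeca-2,6-dien-1-yl]oxy}-2-formyl-3-hydroxy-5-methoxybenzoate | COC(=O)c1cc(OC)c(OC/C=C(\C)CC/C=C(\C)CCCC(C)(C)OC(C)=O)c(O)c1C=O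
F6 | step 9 | methyl 4-{[(2E,6E)-11-acetoxy-3,7,11-trimethyldodeca-2,6-dien-1-yl]oxy}-3-hydroxy-2-(hydroxymethyl)-5-methoxybenzoate | COC(=O)c1cc(OC)c(OC/C=C(\C)CC/C=C(\C)CCCC(C)(C)OC(C)=O)c(O)c1CO
F7 | step 7 | methyl 3-methoxy-4,5-bis(methoxymethoxy)benzoate | COC(=O)c1cc(OC)c(OCOC)c(OCOC)c1
F8 | step 7 | N,N-diethyl-3-methoxy-4,5-bis(methoxymethoxy)benzamide | CCN(CC)C(=O)c1cc(OC)c(OCOC)c(OCOC)c1
F9 | step 7 | N,N-diethyl-2-lithio-5-methoxy-3,4-bis(methoxymethoxy)benzamide | CCN(CC)C(=O)c1cc(OC)c(OCOC)c(OCOC)c1[Li]
F10 | step 7 | N,N-diethyl-2-formyl-5-methoxy-3,4-bis(methoxymethoxy)benzamide | CCN(CC)C(=O)c1cc(OC)c(OCOC)c(OCOC)c1C=O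
F11 | step 7 | N,N-diethyl-2-(hydroxymethyl)-5-methoxy-3,4-bis(methoxymethoxy)benzamide | CCN(CC)C(=O)c1cc(OC)c(OCOC)c(OCOC)c1CO
F12 | step 7 | 4,5-dihydroxy-6-methoxyisobenzofuran-1(3H)-one | COc1cc2c(c(O)c1O)COC2=O
F13 | step 6 | methyl 3,4-diacetoxy-5-methoxybenzoate | COC(=O)c1cc(OC)c(OC(C)=O)c(OC(C)=O)c1
F14 | step 6 | methyl 3-acetoxy-4-hydroxy-5-methoxybenzoate | COC(=O)c1cc(OC)c(O)c(OC(C)=O)c1
F15 | step 6 | methyl 3-acetoxy-5-methoxy-4-{[(2E)-3-methylpenta-2,4-dien-1-yl]oxy}benzoate | COC(=O)c1cc(OC)c(OC/C=C(\C)C=C)c(OC(C)=O)c1
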